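Let it run. The flask is a dynamic kinetic resolution: a racemate, reagent matching the two substrates together, single-handed free catalyst and racemization catalyst.

all flasks: left-handed substrate 0.10 M; right-handed substrate 0.10 M; free catalyst 0.20 mM

|  | reagent | racemization catalyst | remark | time |
|---|---|---|---|---|
| birch | 0.28 M | 1 mM | run made earlier |  |
| oak | 0.44 M | 1 mM | run made earlier |  |
| flask | 0.200 M | 1.0 mM |  | 40 min |

| run | time / min | left-handed substrate / % | right-handed substrate / % |
|---|---|---|---|
| birch | 4.00 | 39.5 | 43.8 |
| birch | 8.00 | 35.2 | 39.7 |
| birch | 12.0 | 33.7 | 36.6 |
| birch | 15.0 | 33.0 | 35.6 |
| birch | 20.0 | 31.2 | 33.7 |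
| birch | 25.0 | 31.1 | 32.9 |
| oak | 2.00 | 39.5 | 43.8 |
| oak | 3.00 | 35.8 | 41.2 |
| oak | 5.00 | 32.6 | 37.6 |
| oak | 8.00 | 29.1 | 33.9 |
| oak | 15.0 | 25.1 | 28.1 |
| oak | 25.0 | 24.0 | 25.3 |

(scatter of a reading: 0.5 percentage points)

- part of the left-handed substrate and right-handed substrate charged together that has reacted at 40 min
- excess of left-handed product over right-handed product in the product at 40 min
- excess of right-handed substrate over left-handed substrate among what is left of the two at 40 min

- free catalyst is single-handed; left-handed substrate and right-handed substrate are mirror images of each other, charged as a racemate, each of them at the stated concentration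
- what was read earlier has a scatter of 0.5 percentage points, one standard deviation
- candidate steps: reagent + free catalyst + left-handed substrate -> free catalyst + left-handed product; reagent + free catalyst + right-handed substrate -> free catalyst + right-handed product; left-handed substrate + racemization catalyst <-> right-handed substrate + racemization catalyst; free catalyst <-> dormant form; 2 free catalyst -> spent catalyst
- an excess is the difference of the two amounts in percent of their sum
- an excess is below zero if the other one leads

In the oak run the substrate excess reads 2.64% at 25.0 min, so I count both substrates as one pool, with fraction s left, used one for one with reagent, of which fraction b is left. If the rate goes as substrate times reagent times a catalyst activity that depends on time, ln(b/s) divided by the charged excess of reagent over substrate gives G, the time integral of rate constant times activity. At 25.0 min the oak run, with 49.3% of substrate and 77.0% of reagent left, gives 1.86 M⁻¹, and the birch run, with the same free catalyst charge, gives 1.86 M⁻¹, alike within the scatter of the readings. So don't take the slowing for a reagent shortage, since oak kept more reagent than substrate. Your flask has the free catalyst charge of oak and no charged excess, so 1/s = 1 + G times the charge of both substrates together, and my reckoning gives 27.1% reacted, a figure for 25.0 min.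

For 40 min the forecast gives 29% reacted, a product excess of 30% and a substrate excess of 0.4%, holding that “the stall comes from catalyst death, not reagent loss”; its conversion, for that later time, stands above my figure.

The flask gives 30.9% reacted, a product excess of 27.0% and a substrate excess of 0.792%.

    reagent + free catalyst + left-handed substrate → free catalyst + left-handed product (k = 2000 M⁻² min⁻¹)
    reagent + free catalyst + right-handed substrate → free catalyst + right-handed product (k = 1100 M⁻² min⁻¹)
    left-handed substrate + racemization catalyst ⇌ right-handed substrate + racemization catalyst, rate k3*[racemization catalyst]*[left-handed substrate] forward; the back reaction follows from the equilibrium constant (k = 65.0 M⁻¹ min⁻¹)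
    free catalyst ⇌ dormant form (K = 1.20, k = 0.0170 min⁻¹)
    2 free catalyst → spent catalyst (k = 860 M⁻¹ min⁻¹)

By the same rule the flask stands at G = 2.24 M⁻¹ at 40 min, above the 1.86 M⁻¹ that oak reached at 25.0 min. The neighbouring flask, charged with 0.80 M of reagent and otherwise unchanged, holds 6.17% of the catalyst charged as free catalyst at 40.0 min, as the flask does with 6.17%. Its G reckons to 2.19 M⁻¹, close to the flask's, and it has reacted 78.5% of its substrate with 80% of its reagent left.

(The readings are simulated for substances that don't exist.)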